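**Retrosynthetic overview**

1. The target is read as the A/B-cis labdane (5R,8S,9R,10S) with H-5, CH3-20, C-11 and the 8-OH all on one face of ring B. The last steps only delete a temporary C1 ketone, saturate C6=C7 and free the 8-OH.
2. Key disconnection: C5–C10 and C8–C9 are made together by a type 1 intramolecular Diels–Alder reaction of the achiral, acyclic trienone 16. Rings A and B form at the same time and all four stereocentres are set.
3. Enabling feature: ring B is a cyclohexane with the C8 carbinol 1,4 to C5 (retron of a C5=C6–C7=C8–O dienol ether), and quaternary C10 is flanked by C1 of ring A. A temporary C1 carbonyl activates the C9=C10 dienophile from inside the tether; a tether carbonyl in the endo position gives the cis fusion and the all-syn array.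
4. Trienone 16 comes from Grignard reagent 14 (C2–C8, C17–C19 with the silyl dienol ether) and 8-oxogeranyl acetate 13 (C1, C9–C16, C20, acetate already in place), followed by oxidation.
5. The left fragment comes from prenal: propargylation, Johnson–Claisen rearrangement (quaternary C4, E-C5=C6), alkyne hydration, dienol silyl ether.

Key step: step 10

Numbering: labdane numbering (C1–C20) is used for the skeleton atoms throughout.

Assumption: the (S)-configured boron Lewis acid of step 10 is taken to deliver the (5R,8S,9R,10S) series; its facial sense for this α-methyl enone cannot be derived from a model here, and if it proves opposite the (R)-catalyst is used with nothing else changed.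

**Route**

Step 1
Reactants: 1 3-methylbut-2-enal (prenal); 2 3-bromoprop-1-yne (propargyl bromide)
Product: 4 2-methylhept-2-en-6-yn-4-ol (racemic), via allenylzinc bromide 3 (not isolated)
Conditions: Zn dust, THF/sat. aq NH4Cl, 0 °C → rt
Reagents that add atoms: none
Why: Barbier propargylation, in which the allenylzinc species adds 1,2 to the enal with propargyl–allenyl transposition; the carbinol centre is racemic and is destroyed in step 2.

Step 2
Reactants: 4 2-methylhept-2-en-6-yn-4-ol
Product: 6 ethyl (4E)-3,3-dimethyloct-4-en-7-ynoate, via mixed ketene acetal 5 (not isolated)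
Conditions: CH3C(OEt)3, EtCO2H (cat.), 140 °C, EtOH distilled off
Reagents that add atoms: triethyl orthoacetate CCOC(C)(OCC)OCC
Why: Johnson–Claisen rearrangement, whose chair [3,3] shift forms the quaternary C4 at the dimethyl-substituted alkene terminus and should deliver the C5=C6 alkene E.

Step 3
Reactants: 6 ethyl (4E)-3,3-dimethyloct-4-en-7-ynoate
Product: 7 (4E)-3,3-dimethyloct-4-en-7-yn-1-ol
Conditions: LiAlH4, Et2O, 0 °C
Reagents that add atoms: none
Why: Standard hydride reduction of the ester; the alkyne and the isolated alkene are inert.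

Step 4
Reactants: 7 (4E)-3,3-dimethyloct-4-en-7-yn-1-ol
Product: 8 (4E)-8-hydroxy-6,6-dimethyloct-4-en-2-one
Conditions: Ph3PAuNTf2 (2 mol%), 1,4-dioxane/H2O, 40 °C
Reagents that add atoms: water O
Why: Gold-catalysed Markovnikov hydration of the terminal alkyne should give the methyl ketone (C8=O) under near-neutral conditions that leave the β,γ-alkene in place.

Step 5
Reactants: 8 (4E)-8-hydroxy-6,6-dimethyloct-4-en-2-one
Product: 9 (4E)-8-bromo-6,6-dimethyloct-4-en-2-one
Conditions: CBr4, PPh3, CH2Cl2, 0 °C
Reagents that add atoms: tetrabromomethane BrC(Br)(Br)Br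
Why: Appel bromination of the primary alcohol under neutral conditions.

Step 6
Reactants: 9 (4E)-8-bromo-6,6-dimethyloct-4-en-2-one
Product: 10 tert-butyl{[(2Z,4E)-8-bromo-6,6-dimethylocta-2,4-dien-2-yl]oxy}dimethylsilane
Conditions: TBSOTf, Et3N, CH2Cl2, −78 → 0 °C
Reagents that add atoms: tert-butyldimethylsilyl trifluoromethanesulfonate CC(C)(C)[Si](C)(C)OS(=O)(=O)C(F)(F)F
Why: Soft enolisation should remove the doubly activated C7–H (allylic and α to the carbonyl) rather than a methyl proton and give the conjugated dienol ether with oxygen cis to the vinyl group (Z), the less strained geometry; the enol ether also masks the C8 ketone for step 8.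

Step 7
Reactants: 11 geranyl acetate
Product: 13 (2E,6E)-3,7-dimethyl-8-oxoocta-2,6-dien-1-yl acetate, via 8-hydroxygeranyl acetate 12 (not isolated)
Conditions: SeO2, 95% EtOH, reflux
Reagents that add atoms: selenium dioxide O=[Se]=O
Why: Allylic oxidation by SeO2 (ene reaction, then [2,3] shift) is selective for the E-methyl group of the terminal trisubstituted alkene and should run on to the E-enal.

Step 8
Reactants: 10 tert-butyl{[(2Z,4E)-8-bromo-6,6-dimethylocta-2,4-dien-2-yl]oxy}dimethylsilane; 13 (2E,6E)-3,7-dimethyl-8-oxoocta-2,6-dien-1-yl acetate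
Product: 15 (2E,6E,12E,14Z)-15-[(tert-butyldimethylsilyl)oxy]-8-hydroxy-3,7,11,11-tetramethylhexadeca-2,6,12,14-tetraen-1-yl acetate (racemic at the carbinol), via Grignard reagent 14 (not isolated)
Conditions: Mg (activated), THF, 35 °C; then 13, THF, −78 °C; aq NH4Cl
Reagents that add atoms: none
Why: Grignard 1,2-addition to the enal at −78 °C should be much faster than attack on the acetate; the new carbinol centre (C1) is removed in step 9.

Step 9
Reactants: 15 allylic alcohol
Product: 16 (2E,6E,12E,14Z)-15-[(tert-butyldimethylsilyl)oxy]-3,7,11,11-tetramethyl-8-oxohexadeca-2,6,12,14-tetraen-1-yl acetate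
Conditions: MnO2 (activated), CH2Cl2, 0 °C → rt, used at once
Reagents that add atoms: none
Why: MnO2 oxidises the allylic alcohol selectively to the E-enone without touching the silyl dienol ether.

Step 10
Reactants: 16 trienone
Product: 17 (5R,8S,9R,10S,13E)-8-[(tert-butyldimethylsilyl)oxy]-1-oxolabda-6,13-dien-15-yl acetate (A/B cis; H-5, CH3-20, C-11 and O-8 on one face)
Conditions: (S)-B-(2-methylphenyl)oxazaborolidine from α,α-diphenylprolinol (20 mol%), AlBr3 (16 mol%), CH2Cl2, −78 → −40 °C
Reagents that add atoms: none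
Why: The chiral boron Lewis acid binds the C1 ketone, and enone and dienol ether close through a concerted, asynchronous endo [4+2] transition state (type 1 intramolecular Diels–Alder reaction of a 1,7,9-decatrien-3-one); the closest precedent is cationic oxazaborolidine catalysis of enone Diels–Alder reactions. Ring A (six-membered) is closed by the C5–C10 bond across the four-atom tether with the tether carbonyl endo, and ring B is the cyclohexene of the cycloaddition, completed by the C8–C9 bond. The endo tether carbonyl puts C1 and C4 on one face and so gives the cis fusion (C5, C10); the E-enone carries C11 syn to CH3-20 (C9); the Z enol ether, with oxygen inside the diene, places O8 syn to H5, CH3-20 and C11 (C8). The absolute sense comes from the catalyst, which shields one enantiotopic face of the bound enone. The step needs endo over exo closure and a concerted path instead of stepwise Mukaiyama–Michael addition (the dienol ether oxygen sits on the electronically less favourable terminus for an in-tether acceptor); the in-tether carbonyl, the low temperature and the fixed six-membered tether are relied on for this.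

Step 11
Reactants: 17 cycloadduct
Product: 18 (5R,8S,9R,10S,13E)-8-hydroxy-1-oxolabda-6,13-dien-15-yl acetate
Conditions: TBAF, AcOH (1:1), THF, rt
Reagents that add atoms: none
Why: Fluoride cleaves the tertiary silyl ether, and the acetic acid buffer protects the primary acetate.

Step 12
Reactants: 18 allylic tertiary alcohol
Product: 19 (5R,8S,9R,10S,13E)-8-hydroxy-1-oxolabd-13-en-15-yl acetate
Conditions: H2 (10 bar), [Rh(nbd)(dppb)]BF4 (5 mol%), CH2Cl2, rt
Reagents that add atoms: none
Why: Hydroxyl-directed homogeneous hydrogenation, in which the cationic rhodium catalyst binds the allylic 8-OH and reduces C6=C7 while the non-coordinating trisubstituted C13=C14 alkene should stay; no stereocentre is formed.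

Step 13
Reactants: 19 keto alcohol
Product: 20 (5R,8S,9R,10S,13E)-8-hydroxy-1-[2-(4-methylbenzenesulfonyl)hydrazinylidene]labd-13-en-15-yl acetate (C=N geometry immaterial)
Conditions: TsNHNH2, PPTS (cat.), THF, 50 °C
Reagents that add atoms: 4-methylbenzenesulfonohydrazide Cc1ccc(cc1)S(=O)(=O)NN
Why: Condensation of the C1 ketone with tosylhydrazine; C10 is quaternary and C2 carries no stereocentre, so nothing can epimerise.

Step 14
Reactants: 20 tosylhydrazone
Product: 23 (5R,8S,9R,10S,13E)-8-hydroxylabd-13-en-15-yl acetate (target), via N-boryl tosylhydrazine 21 (not isolated), via alkyldiazene 22 (not isolated)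
Conditions: catecholborane, CHCl3, 0 °C → rt; then NaOAc·3H2O, reflux
Reagents that add atoms: none
Why: Tosylhydrazone reduction by catecholborane, then acetate-induced loss of sulfinate and N2, replaces C=N by CH2 under near-neutral conditions that should spare the acetate, the alkene and the tertiary alcohol.

**Compound list**

1 | 3-methylbut-2-enal (prenal) | CC(C)=CC=O | starting material
2 | 3-bromoprop-1-yne (propargyl bromide) | C#CCBr | starting material
3 | propa-1,2-dienylzinc bromide (allenylzinc bromide, not isolated) | C=C=C[Zn]Br | intermediate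
4 | 2-methylhept-2-en-6-yn-4-ol (racemic) | CC(C)=CC(O)CC#C | intermediate
5 | 4-[(1-ethoxyethenyl)oxy]-2-methylhept-2-en-6-yne (mixed ketene acetal, not isolated) | CC(C)=CC(CC#C)OC(=C)OCC | intermediate
6 | ethyl (4E)-3,3-dimethyloct-4-en-7-ynoate | CCOC(=O)CC(C)(C)/C=C/CC#C | intermediate
7 | (4E)-3,3-dimethyloct-4-en-7-yn-1-ol | OCCC(C)(C)/C=C/CC#C | intermediate
8 | (4E)-8-hydroxy-6,6-dimethyloct-4-en-2-one | CC(=O)C/C=C/C(C)(C)CCO | intermediate
9 | (4E)-8-bromo-6,6-dimethyloct-4-en-2-one | CC(=O)C/C=C/C(C)(C)CCBr | intermediate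
10 | tert-butyl{[(2Z,4E)-8-bromo-6,6-dimethylocta-2,4-dien-2-yl]oxy}dimethylsilane | C/C(O[Si](C)(C)C(C)(C)C)=C/C=C/C(C)(C)CCBr | intermediate
11 | geranyl acetate, (2E)-3,7-dimethylocta-2,6-dien-1-yl acetate | CC(=O)OC/C=C(\C)CCC=C(C)C | starting material
12 | (2E,6E)-8-hydroxy-3,7-dimethylocta-2,6-dien-1-yl acetate (not isolated) | CC(=O)OC/C=C(\C)CC/C=C(\C)CO | intermediate
13 | (2E,6E)-3,7-dimethyl-8-oxoocta-2,6-dien-1-yl acetate | CC(=O)OC/C=C(\C)CC/C=C(\C)C=O | intermediate
14 | {(4E,6Z)-7-[(tert-butyldimethylsilyl)oxy]-3,3-dimethylocta-4,6-dien-1-yl}magnesium bromide (not isolated) | C/C(O[Si](C)(C)C(C)(C)C)=C/C=C/C(C)(C)CC[Mg]Br | intermediate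
15 | (2E,6E,12E,14Z)-15-[(tert-butyldimethylsilyl)oxy]-8-hydroxy-3,7,11,11-tetramethylhexadeca-2,6,12,14-tetraen-1-yl acetate (racemic carbinol) | C/C(O[Si](C)(C)C(C)(C)C)=C/C=C/C(C)(C)CCC(O)/C(C)=C/CC/C(C)=C/COC(C)=O | intermediate
16 | (2E,6E,12E,14Z)-15-[(tert-butyldimethylsilyl)oxy]-3,7,11,11-tetramethyl-8-oxohexadeca-2,6,12,14-tetraen-1-yl acetate | C/C(O[Si](C)(C)C(C)(C)C)=C/C=C/C(C)(C)CCC(=O)/C(C)=C/CC/C(C)=C/COC(C)=O | intermediate
17 | (5R,8S,9R,10S,13E)-8-[(tert-butyldimethylsilyl)oxy]-1-oxolabda-6,13-dien-15-yl acetate (A/B cis) | CC(=O)OC/C=C(\C)CC[C@@H]1[C@@]2(C)C(=O)CCC(C)(C)[C@H]2C=C[C@]1(C)O[Si](C)(C)C(C)(C)C | intermediate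
18 | (5R,8S,9R,10S,13E)-8-hydroxy-1-oxolabda-6,13-dien-15-yl acetate | CC(=O)OC/C=C(\C)CC[C@@H]1[C@@]2(C)C(=O)CCC(C)(C)[C@H]2C=C[C@]1(C)O | intermediate
19 | (5R,8S,9R,10S,13E)-8-hydroxy-1-oxolabd-13-en-15-yl acetate | CC(=O)OC/C=C(\C)CC[C@@H]1[C@@]2(C)C(=O)CCC(C)(C)[C@H]2CC[C@]1(C)O | intermediate
20 | (5R,8S,9R,10S,13E)-8-hydroxy-1-[2-(4-methylbenzenesulfonyl)hydrazinylidene]labd-13-en-15-yl acetate | CC(=O)OC/C=C(\C)CC[C@@H]1[C@@]2(C)C(=NNS(=O)(=O)c3ccc(C)cc3)CCC(C)(C)[C@H]2CC[C@]1(C)O | intermediate
21 | N-(1,3,2-benzodioxaborol-2-yl) tosylhydrazine at C1 (C1 epimers, not isolated) | CC(=O)OC/C=C(\C)CC[C@@H]1[C@@]2(C)C(N(NS(=O)(=O)c3ccc(C)cc3)B3Oc4ccccc4O3)CCC(C)(C)[C@H]2CC[C@]1(C)O | intermediate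
22 | C1 alkyldiazene (C1 epimers, not isolated) | CC(=O)OC/C=C(\C)CC[C@@H]1[C@@]2(C)C(N=N)CCC(C)(C)[C@H]2CC[C@]1(C)O | intermediate
23 | (5R,8S,9R,10S,13E)-8-hydroxylabd-13-en-15-yl acetate | CC(=O)OC/C=C(\C)CC[C@@H]1[C@@]2(C)CCCC(C)(C)[C@H]2CC[C@]1(C)O | target

**Summary**

Total step count: 14. Longest linear sequence: 13 steps (steps 1–6 and 8–14; step 7 is the side branch).

Steps most likely to fail:

1. Step 10. Facial selection by the catalyst may be poor, endo closure may erode (the C11 chain sits next to the inside silyloxy group), or the Lewis acid may trigger stepwise silyl transfer instead of cycloaddition. Fallback: starting from 16, an uncatalysed thermal cycloaddition (toluene, 80 °C, BHT), which relies only on the endo preference of the tether carbonyl, should give the racemate, that is 17 together with its mirror image (5S,8R,9S,10R,13E)-8-[(tert-butyldimethylsilyl)oxy]-1-oxolabda-6,13-dien-15-yl acetate F1. The enantiomers are separated by preparative chromatography on a chiral stationary phase, and the route is rejoined at 17.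

2. Step 4. The β,γ-double bond may migrate into conjugation, or the gold catalyst may engage the 1,4-enyne instead of hydrating the alkyne. Fallback: starting from 1, addition of allylmagnesium bromide gives 2-methylhepta-2,6-dien-4-ol F2. Johnson–Claisen rearrangement with triethyl orthoacetate, through the ketene acetal 4-[(1-ethoxyethenyl)oxy]-2-methylhepta-2,6-diene F3, gives ethyl (4E)-3,3-dimethylocta-4,7-dienoate F4. LiAlH4 reduction gives (4E)-3,3-dimethylocta-4,7-dien-1-ol F5, and Wacker oxidation of the terminal alkene (PdCl2 cat., CuCl, O2, DMF/H2O) returns to the route at 8.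

3. Step 13. The hindered C1 ketone next to quaternary C10 may not condense, or the acid may dehydrate the tertiary alcohol. Fallback: starting from 19, NaBH4 (EtOH, 0 °C) gives (5R,8S,9R,10S,13E)-1,8-dihydroxylabd-13-en-15-yl acetate F6. 1,1'-Thiocarbonyldiimidazole (DMAP, toluene, 80 °C) acylates only the secondary 1-OH to give the 1-O-(imidazol-1-ylcarbonothioyl) derivative F7, and Barton–McCombie deoxygenation (Bu3SnH, AIBN, toluene, reflux) gives 23 directly.

Further compounds
F1 | step 10 | (5S,8R,9S,10R,13E)-8-[(tert-butyldimethylsilyl)oxy]-1-oxolabda-6,13-dien-15-yl acetate (enantiomer of 17) | CC(=O)OC/C=C(\C)CC[C@H]1[C@]2(C)C(=O)CCC(C)(C)[C@@H]2C=C[C@@]1(C)O[Si](C)(C)C(C)(C)C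
F2 | step 4 | 2-methylhepta-2,6-dien-4-ol (racemic) | CC(C)=CC(O)CC=C
F3 | step 4 | 4-[(1-ethoxyethenyl)oxy]-2-methylhepta-2,6-diene (not isolated) | CC(C)=CC(CC=C)OC(=C)OCC
F4 | step 4 | ethyl (4E)-3,3-dimethylocta-4,7-dienoate | CCOC(=O)CC(C)(C)/C=C/CC=C
F5 | step 4 | (4E)-3,3-dimethylocta-4,7-dien-1-ol | OCCC(C)(C)/C=C/CC=C
F6 | step 13 | (5R,8S,9R,10S,13E)-1,8-dihydroxylabd-13-en-15-yl acetate (C1 epimers) | CC(=O)OC/C=C(\C)CC[C@@H]1[C@@]2(C)C(O)CCC(C)(C)[C@H]2CC[C@]1(C)O
F7 | step 13 | (5R,8S,9R,10S,13E)-8-hydroxy-1-[(1H-imidazol-1-ylcarbonothioyl)oxy]labd-13-en-15-yl acetate (C1 epimers) | CC(=O)OC/C=C(\C)CC[C@@H]1[C@@]2(C)C(OC(=S)n3ccnc3)CCC(C)(C)[C@H]2CC[C@]1(C)O
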